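A small charge of reagent, 0.90 equiv in the violet run, raised the target to 6.2 % of the solid substrate charged, and I wanted to learn from that what a flask given 1.80 equiv would do.

the same everywhere: solid substrate 20 mM

| flask | reagent | protic impurity | remark | time |
|---|---|---|---|---|
| violet | 0.90 equiv (fed, over 30 s) | 10 mM | run made earlier |  |
| amber | 3.6 equiv (fed, over 30 s) | 10 mM | run made earlier |  |
| flask | 1.80 equiv (fed, over 30 s) | 10.0 mM |  | 3.0 h |

- violet (time / h: solid substrate / %, target / %): 0.200: 0.6, 6.5; 0.667: 0, 7.3; 1.00: 0, 6.8; 1.50: 0, 6.2; 2.50: 0, 6.2; 3.00: 0.3, 6.2
- amber (time / h: solid substrate / %, target / %): 0.250: 0, 20.2; 0.417: 0.6, 17.7; 0.667: 0, 19.9; 1.00: 0, 19.3; 2.00: 0, 18.0; 3.00: 0.1, 20.0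

(scatter of a reading: 1 percentage point)

1. why nothing more happens at 3.0 h, or that something still does (for what has run out or reacted, a solid counts together with what of it has only dissolved) (it is still moving / the reagent has run out first / all of the solid substrate has reacted / forward and back rates have come level)
2. part of the solid substrate that has turned into other species by 3.0 h (what has only dissolved does not count)
3. amount of target at 3.0 h, in percent of the solid substrate charged

- solid substrate is a solid; its amount is given per volume of the solution
- the numbers in the tables scatter with a standard deviation of 1 percentage point
- what may be going on: solid substrate <-> dissolved substrate; dissolved substrate + reagent -> target; reagent -> side product; solid substrate + protic impurity -> quenched substrate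
- at the start none of the solid substrate is in solution
- what has only dissolved of solid substrate counts as not reacted
- the reaction counts as stopped when no species that holds the solid substrate changes by six tenths of a point or more over the second half of the time

My first question was whether the clock matters. In the violet run the target read 6.5 % at 0.200 h and 6.2 % at 3.00 h, and in the amber run 20.2 % at 0.250 h and 20.0 % at 3.00 h. Within the scatter of 1 percentage point both stood flat from the first sample, so I could leave time out.

My second question was how the reagent divides. It can react with the dissolved substrate to give target, or it can go to side product. If both steps are first order in c(reagent), dividing one rate by the other removes time and c(reagent), and c(dissolved substrate) remains in the ratio. So I counted target made per reagent charged, which read 6.89 % in violet and 5.56 % in amber. This capture share, a selectivity factor taken over the whole feed, is a reading with the scatter of its target value. It says that nearly all of the amber reagent did not become target.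

My third question was what the flask's share would be. The flask's charge is twice the violet charge and half the amber charge, so I took the geometric mean, 6.19 %, and this gave target 11.1 %, which is lower than the forecast's value.

The forecast said the reagent has run out first, with conversion 55 % and target 11.7 %, holding that “the yield bends as the substrate pool depletes”.

The flask showed that the reagent has run out first, with 0 % of it left at 3.00 h, conversion 60.6 % and target 11.2 %.

    solid substrate ⇌ dissolved substrate, rate k1*(cs1 - [dissolved substrate]) while solid is left; crystals form when [dissolved substrate] > cs1 (solubility = 11.0 mM, k = 0.0170 s⁻¹)
    dissolved substrate + reagent → target (k = 2.00 L mol⁻¹ s⁻¹)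
    reagent → side product (k = 0.0890 s⁻¹)
    solid substrate + protic impurity → quenched substrate (k = 10.0 L mol⁻¹ s⁻¹)

The forecast's conversion stood 5.6 points below the flask's, while the flask's capture share came to 6.22 %. A neighbouring flask took 3.10 equiv of reagent, all else as in the recipe, a charge nearer the amber charge than the charge of the asked flask. So I multiplied the amber capture share 5.56 % by that charge and got 17.2 %. That neighbouring flask ended with 0 % of its reagent left and target at 16.9 %.

The numbers in the tables are simulated with constants of no real substance; the scatter is artificial.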